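All runs were generated by integration for an exercise; the scatter is artificial.

A fraction of the charge per hour is the unit for this flask, with intermediate B plus target counted as what has come through from the solid.

| setting | Wednesday's | Sunday's | flask |
|---|---|---|---|
| solid substrate | 0.34 M | 0.75 M | 0.50 M |
| capture agent | 0.50 M | 0.50 M | 0.500 M |
| remark | run made earlier | run made earlier |  |
| time |  |  | 2.5 d |

| run | time / h | intermediate B / % | target / % |
|---|---|---|---|
| Wednesday's | 0.667 | 19 | 1 |
| Wednesday's | 2.00 | 56 | 20 |
| Wednesday's | 5.00 | 25 | 51 |
| Wednesday's | 15.0 | 0 | 77 |
| Wednesday's | 50.0 | 0 | 76 |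
| Sunday's | 0.667 | 10 | 0 |
| Sunday's | 2.00 | 34 | 9 |
| Sunday's | 5.00 | 36 | 44 |
| Sunday's | 15.0 | 5 | 77 |
| Sunday's | 50.0 | 2 | 75 |

(scatter of a reading: 1.5 percentage points)

* the best time, 2.5 d at the latest, for intermediate B
* the amount of intermediate B, in percent of the solid substrate charged, at that time
* the first time at which intermediate B reaches 27%, in the same percent

- at the start none of the solid substrate is in solution
- a reading or a percentage of target counts all its forms, free or not

Two chemists dispute the flask. The second treats the path from solid to target as a line of fixed time constants, so percentages would not depend on the charge and the flask would repeat Wednesday's run, the nearer one. That puts the highest reading at 2.00 h and the passage of 27%, read between readings, at 0.955 h.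

The first chemist, whose side I take, objects. At the first reading the sum stands at 20.0% in Wednesday's run, twice Sunday's 10.0%, and the charges stand in a ratio of 2.21. So in these two runs the solid gives about the same amount per hour, although their charges differ. Sunday's sum climbs by 0.248 h⁻¹ of its charge between its first two readings. Scaled to this flask, the supply rate, the fraction of the charge delivered per hour, is 0.371 h⁻¹. Traced back, Sunday's supply starts at 0.263 h.

Wednesday's fall gives B a loss constant of 0.269 h⁻¹. Even at 56% that loses 0.151 h⁻¹, less than the supply, so I expect B in this flask to climb until supply stops. With Wednesday's plateau of 77% delivered, I reckon that at 2.34 h, later than the second chemist's time.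

For 27%, a first pass without loss needs 0.727 h of supply. But B is lost meanwhile at about half its final level, so putting that time back gives 0.798 h, and once more 0.805 h. My crossing is therefore 1.07 h.

The forecast sides with the first chemist, “dissolution is saturation-limited”, and gives 0.098 d, 56% and 1.1 h.

    intermediate A → intermediate B (k = 0.00130 s⁻¹)
    intermediate B → intermediate C (k = 7.80 × 10⁻⁵ s⁻¹)
    intermediate A + capture agent → trapped intermediate (k = 8.70 × 10⁻⁴ M⁻¹ s⁻¹)
    crystals ⇌ target, rate k4*(cs4 - [target]) while solid is left; crystals form when [target] > cs4 (solubility = 0.0770 M, k = 0.130 s⁻¹)
    starting material → intermediate A (k = 0.00120 s⁻¹)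
    solid substrate ⇌ starting material, rate k6*(cs6 - [starting material]) while solid is left; crystals form when [starting material] > cs6 (solubility = 0.0820 M, k = 0.00240 s⁻¹)
    intermediate C → target (k = 0.0330 s⁻¹)

The flask peaks at 0.0983 d with 54.3% and passes 27% at 1.09 h, against my 0.0975 d and 1.07 h. At the peak the solid substrate stands at 0%, with 1.97% as starting material and 3.26% as intermediate A still on the way. With the capture agent held as charged, the second chemist's region lies at charges under the saturation level of starting material, 0.082 M. With half the charge the supply rate is 0.742 h⁻¹, which puts the peak at 0.0542 d; that flask gives 0.0609 d.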